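Beside this flask stood a neighbour with less initiator, and the question I carried between them was how much free monomer a charge of initiator can draw into chains before its living ends die.

free monomer 0.40 M; initiator 3.8 mol%; time 40 h

    monomer in chains + living end → free monomer + living end, rate k1*[living end] as long as [monomer in chains] is above zero (k1 = 0.20 h⁻¹)
    free monomer + living end → monomer in chains + living end, rate k2*[living end]*[free monomer] (k2 = 8.0 M⁻¹ h⁻¹)
    free monomer + initiator → living end + monomer in chains (k3 = 4.8 M⁻¹ h⁻¹)
    living end + free monomer → dead end (k4 = 0.47 M⁻¹ h⁻¹)
    free monomer → decomposition product (k5 = 4.3 × 10⁻⁴ h⁻¹)

- average number of monomer units in a chain (chains begun, living or dead) at 40 h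
- part of the free monomer that has reacted at 40 h

- the average divides the monomer in chains by the number of chains begun, living and dead together
- run time (flask): 40 h

I reckoned with the rate. At the charged free monomer the initiator had a half-life of 0.361 h, short against 40 h, so I took the ends as begun at once. Free monomer then entered chains at 0.122 h⁻¹, a pseudo-first-order rate while the ends stood constant.

I then took what slowed it, factor by factor. Growth and killing both go as [living end][free monomer], so each end lost meant on average 17.0 units added, before any were taken back. The initiator loading times that ratio is the end budget, 64.7% of the charge: the gross additions, reverse step aside, by the time the ends reach zero, so their factor on the rate falls to zero there. On that count free monomer stood at 35.3% of its charge at that point, and its factor on the rate is the same. The reverse step took back 6.25% of the additions at the start and 17.7% at the budget's edge.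

An end's lifetime near that edge was 15.1 h, and 40 h is 2.65 such lifetimes, which left 7.07% of the ends in my count, so I reckoned up to the budget's edge. With the mean reverse share, each end kept 15.0 units net, plus one from its start, and one more free monomer went in its death. I committed to a dp of 16.0 and 64.5% reacted.

The forecast gave 15.8 (14.5 to 17) and 64.5% (60% to 68%), holding that “the ends run out before the monomer can fall to its roughly 0.024 M equilibrium level”. My dp of 16.0 lay above its value.

The flask gave 15.8 and 64.5%, inside the forecast's ranges. Living end stood at 4.71 × 10⁻⁴ M at 40.0 h, 3.10% of the initiator charge. The budget still held by those ends was 2.00% of the charge in gross additions, and by 400 h monomer in chains in this flask had gone from 60.0% to 61.7%.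

In the neighbour with 1.5 mol% of initiator, the budget came to 25.5% of the charge in gross additions. The computed neighbour had 27.9% reacted, with 25.1% as monomer in chains.

The numbers of this flask are assumed; the run is a simulation.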